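The target is a C2-symmetric C40 polyene whose two identical end rings (ring A, carotenoid atoms C1–C6) carry oxygen on the adjacent carbons C3 and C4. The route halves the molecule at C15=C15' and rests on forming the C3–C4 ring bond: because both carbons are oxygenated, two aldehyde carbons can be joined by polarity reversal. An azolium carbene turns the C3 aldehyde of an acyclic 1,6-dialdehyde into an acyl-anion equivalent that adds to the C4 aldehyde, closing ring A as the 3-oxo-4-hydroxy compound and setting C4 in one operation. The dialdehyde already holds C5, C6 and the (E)-C7=C8 PMB allyl ether, installed by an Ireland–Claisen rearrangement.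

Key step: step 9

Remark: carotenoid numbering (ring C1–C6, chain C7–C15) is used for all intermediates; PMB = 4-methoxybenzyl, TBS = tert-butyldimethylsilyl; the target is drawn as the free bis(hydrogen sulfate), so the last operation liberates it from its trimethylammonium salt on an acidic resin (a salt form would be preferred for storage), and all polyenes are handled under argon in dim light.

Step 1
Reactants: 1 (R)-solketal [(4R)-2,2-dimethyl-1,3-dioxolane-4-methanol]; 2 2-methylprop-1-en-1-ylmagnesium bromide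
Product: 4 1-[(4S)-2,2-dimethyl-1,3-dioxolan-4-yl]-3-methylbut-2-en-1-ol (both carbinol epimers), via (S)-glyceraldehyde acetonide 3 (not isolated)
Conditions: (COCl)2, DMSO, CH2Cl2, −78 °C; Et3N, −78 → −30 °C; then 2 (5 equiv), THF, −78 → 0 °C; aq. NH4Cl
Reagents that add atoms: none
Why: Swern oxidation followed by Grignard addition in the same flask is an established way to use a configurationally labile α-alkoxy aldehyde without isolating it; the dioxolane stereocentre comes from the chiral pool and the new carbinol centre needs no control because it becomes sp2 in step 2.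

Step 2
Reactants: 4 1-[(4S)-2,2-dimethyl-1,3-dioxolan-4-yl]-3-methylbut-2-en-1-ol
Product: 6 methyl (E)-5-[(4R)-2,2-dimethyl-1,3-dioxolan-4-yl]-3,3-dimethylpent-4-enoate, via mixed ketene acetal 5 (not isolated)
Conditions: MeC(OMe)3 (excess), EtCO2H (cat.), 130–140 °C, MeOH distilled off
Reagents that add atoms: trimethyl orthoacetate COC(C)(OC)OC
Why: Johnson–Claisen (orthoester Claisen) rearrangement of a secondary prenyl-type allylic alcohol passes through a chair with the dioxolanyl group equatorial and so should build the quaternary C1 and the (E)-alkene, while the dioxolane stereocentre is untouched (its descriptor changes to R by priority only).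

Step 3
Reactants: 6 methyl (E)-5-[(4R)-2,2-dimethyl-1,3-dioxolan-4-yl]-3,3-dimethylpent-4-enoate
Product: 7 methyl (4E,6R)-6,7-dihydroxy-3,3-dimethylhept-4-enoate
Conditions: sulfonic acid cation-exchange resin (H+ form), MeOH, rt
Reagents that add atoms: none
Why: Acid-catalysed transacetalisation with methanol removes the isopropylidene group without touching the methyl ester or the allylic stereocentre, and the (E)-alkene between hydroxyl and ester rules out lactonisation.

Step 4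
Reactants: 7 methyl (4E,6R)-6,7-dihydroxy-3,3-dimethylhept-4-enoate
Product: 9 methyl (4E,6R)-6-hydroxy-7-[(4-methoxybenzyl)oxy]-3,3-dimethylhept-4-enoate, via dibutylstannylene acetal 8 (not isolated)
Conditions: Bu2SnO, toluene, reflux (water removed); then PMBCl, Bu4NI (cat.), 90 °C
Reagents that add atoms: 4-methoxybenzyl chloride COc1ccc(CCl)cc1
Why: Stannylene-acetal-mediated mono-alkylation of a terminal 1,2-diol is reliably selective for the primary oxygen and leaves the secondary allylic hydroxyl free with its configuration unchanged.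

Step 5
Reactants: 9 methyl (4E,6R)-6-hydroxy-7-[(4-methoxybenzyl)oxy]-3,3-dimethylhept-4-enoate; 10 propanoyl chloride
Product: 11 methyl (4E,6R)-7-[(4-methoxybenzyl)oxy]-3,3-dimethyl-6-(propanoyloxy)hept-4-enoate
Conditions: pyridine, DMAP (cat.), CH2Cl2, 0 °C → rt
Reagents that add atoms: none
Why: Pyridine/DMAP-promoted acylation of a secondary alcohol by an acid chloride proceeds with retention at the carbinol carbon.

Step 6
Reactants: 11 methyl (4E,6R)-7-[(4-methoxybenzyl)oxy]-3,3-dimethyl-6-(propanoyloxy)hept-4-enoate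
Product: 14 (2R,3R)-6-methoxy-3-{(E)-3-[(4-methoxybenzyl)oxy]prop-1-en-1-yl}-2,4,4-trimethyl-6-oxohexanoic acid, via (E)-trimethylsilyl ketene acetal 12 (not isolated), via trimethylsilyl ester 13 (not isolated)
Conditions: LiN(i-Pr)2 (1.2 equiv), THF, −78 °C; Me3SiCl/Et3N, −78 °C → rt, then 60 °C; aq. HCl work-up
Reagents that add atoms: none
Why: Ireland–Claisen rearrangement, in which kinetic deprotonation of the unhindered propanoate CH2 in THF gives the enolate with methyl cis to the allyloxy oxygen, silylation fixes it as the (E)-silyl ketene acetal, and a chair with the CH2OPMB and tert-alkyl groups equatorial transfers the (R)-carbinol configuration to C5 (R) and C6 (R) in the anti sense with an (E)-C7=C8 bond (any silyl ketene acetal of the hindered methyl ester cannot rearrange and reverts on work-up).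

Step 7
Reactants: 14 (2R,3R)-6-methoxy-3-{(E)-3-[(4-methoxybenzyl)oxy]prop-1-en-1-yl}-2,4,4-trimethyl-6-oxohexanoic acid
Product: 15 (2R,3R)-3-{(E)-3-[(4-methoxybenzyl)oxy]prop-1-en-1-yl}-2,4,4-trimethylhexane-1,6-diol
Conditions: LiAlH4, THF, 0 °C → rt; aq. NaOH work-up
Reagents that add atoms: none
Why: Hydride reduction with LiAlH4 takes the carboxylic acid and the methyl ester together to the 1,6-diol without affecting the PMB ether, the alkene or the two stereocentres.

Step 8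
Reactants: 15 (2R,3R)-3-{(E)-3-[(4-methoxybenzyl)oxy]prop-1-en-1-yl}-2,4,4-trimethylhexane-1,6-diol
Product: 16 (2R,3R)-3-{(E)-3-[(4-methoxybenzyl)oxy]prop-1-en-1-yl}-2,4,4-trimethylhexanedial
Conditions: Dess–Martin periodinane, NaHCO3, CH2Cl2, 0 °C → rt; crude product used at once
Reagents that add atoms: none
Why: Buffered Dess–Martin oxidation converts both primary alcohols to aldehydes under non-basic conditions that should not epimerise C5 next to the branched C4 aldehyde.

Step 9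
Reactants: 16 (2R,3R)-3-{(E)-3-[(4-methoxybenzyl)oxy]prop-1-en-1-yl}-2,4,4-trimethylhexanedial
Product: 17 (2S,3R,4R)-2-hydroxy-4-{(E)-3-[(4-methoxybenzyl)oxy]prop-1-en-1-yl}-3,5,5-trimethylcyclohexan-1-one
Conditions: 2-(pentafluorophenyl)-6,7-dihydro-5H-pyrrolo[2,1-c][1,2,4]triazol-2-ium tetrafluoroborate (15 mol%), i-Pr2NEt (15 mol%), CH2Cl2 (0.02 M), rt, argon
Reagents that add atoms: none
Why: Deprotonation of the triazolium salt gives the free carbene, which adds to the less hindered C3 aldehyde (α-CH2) and after proton transfer forms the nucleophilic enaminol (Breslow intermediate); its carbon attacks the C4 aldehyde and collapse of the adduct releases the carbene and the 3-oxo-4-hydroxy ring. The closest known reaction type is the azolium-carbene-catalysed intramolecular benzoin (acyloin) cyclisation of aliphatic dialdehydes to 2-hydroxycycloalkanones. Ring A closes in the 6-exo-trig mode, the C4 carbonyl lying outside the forming ring. The new C4 stereocentre is controlled by a chair-like transition state with the C5 methyl and the C6 alkenyl chain equatorial and the aldehyde oxygen in the equatorial site, hydrogen-bonded to the enaminol hydroxyl, which places the C4 hydroxyl trans to the C5 methyl; this equatorial ketol is also expected to be the more stable C4 epimer. The step needs acyl-anion formation at C3 and not at C4 and must outrun aldol closure and C5 epimerisation; the α- and β-branched C4 aldehyde is the poorer site for carbene addition, and the weak amine base, room temperature and high dilution disfavour enolate pathways and intermolecular coupling.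

Step 10
Reactants: 17 (2S,3R,4R)-2-hydroxy-4-{(E)-3-[(4-methoxybenzyl)oxy]prop-1-en-1-yl}-3,5,5-trimethylcyclohexan-1-one
Product: 18 (2S,3R,4R)-2-[(tert-butyldimethylsilyl)oxy]-4-{(E)-3-[(4-methoxybenzyl)oxy]prop-1-en-1-yl}-3,5,5-trimethylcyclohexan-1-one
Conditions: t-BuMe2SiCl, imidazole, DMF, rt → 40 °C
Reagents that add atoms: tert-butyldimethylsilyl chloride CC(C)(C)[Si](C)(C)Cl
Why: Imidazole-promoted silylation of the equatorial secondary hydroxyl uses no strong base, so the C4 oxygen is capped without ketol transposition or epimerisation.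

Step 11
Reactants: 18 (2S,3R,4R)-2-[(tert-butyldimethylsilyl)oxy]-4-{(E)-3-[(4-methoxybenzyl)oxy]prop-1-en-1-yl}-3,5,5-trimethylcyclohexan-1-one
Product: 19 (1R,2S,3R,4R)-2-[(tert-butyldimethylsilyl)oxy]-4-{(E)-3-[(4-methoxybenzyl)oxy]prop-1-en-1-yl}-3,5,5-trimethylcyclohexan-1-ol
Conditions: Li[HB(sec-Bu)3], THF, −78 °C; aq. NH4Cl
Reagents that add atoms: none
Why: Reduction of a cyclohexanone by a bulky trialkylborohydride occurs from the equatorial direction, here reinforced by the axial C1 methyl that blocks the axial trajectory at C3, and should give the axial (3R) alcohol cis to the C4 silyloxy group.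

Step 12
Reactants: 19 (1R,2S,3R,4R)-2-[(tert-butyldimethylsilyl)oxy]-4-{(E)-3-[(4-methoxybenzyl)oxy]prop-1-en-1-yl}-3,5,5-trimethylcyclohexan-1-ol
Product: 20 (1R,2S,3R,4R)-2-[(tert-butyldimethylsilyl)oxy]-4-[(E)-3-hydroxyprop-1-en-1-yl]-3,5,5-trimethylcyclohexan-1-ol
Conditions: DDQ, CH2Cl2/pH 7 buffer, 0 °C
Reagents that add atoms: none
Why: Oxidative cleavage of a 4-methoxybenzyl ether by DDQ spares the silyl ether, the free secondary alcohol and the disubstituted alkene, and any over-oxidation would only give the enal wanted in step 13.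

Step 13
Reactants: 20 (1R,2S,3R,4R)-2-[(tert-butyldimethylsilyl)oxy]-4-[(E)-3-hydroxyprop-1-en-1-yl]-3,5,5-trimethylcyclohexan-1-ol
Product: 21 (E)-3-{(1R,4R,5S,6R)-5-[(tert-butyldimethylsilyl)oxy]-4-hydroxy-2,2,6-trimethylcyclohexyl}prop-2-enal
Conditions: activated MnO2, CH2Cl2, rt
Reagents that add atoms: none
Why: MnO2 oxidises allylic alcohols selectively, so the primary allylic hydroxyl gives the (E)-enal while the saturated axial C3 hydroxyl is left alone.

Step 14
Reactants: 21 (E)-3-{(1R,4R,5S,6R)-5-[(tert-butyldimethylsilyl)oxy]-4-hydroxy-2,2,6-trimethylcyclohexyl}prop-2-enal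
Product: 22 (E)-4-{(1R,4R,5S,6R)-5-[(tert-butyldimethylsilyl)oxy]-4-hydroxy-2,2,6-trimethylcyclohexyl}but-3-en-2-ol (both carbinol epimers)
Conditions: MeMgBr (3 equiv), THF, −78 → 0 °C; aq. NH4Cl
Reagents that add atoms: methylmagnesium bromide C[Mg]Br
Why: Grignard 1,2-addition to an enal installs the C19 methyl carbon, the first equivalent being consumed by the C3 hydroxyl, and the new carbinol centre needs no control because step 15 removes it.

Step 15
Reactants: 22 (E)-4-{(1R,4R,5S,6R)-5-[(tert-butyldimethylsilyl)oxy]-4-hydroxy-2,2,6-trimethylcyclohexyl}but-3-en-2-ol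
Product: 23 (E)-4-{(1R,4R,5S,6R)-5-[(tert-butyldimethylsilyl)oxy]-4-hydroxy-2,2,6-trimethylcyclohexyl}but-3-en-2-one
Conditions: activated MnO2, CH2Cl2, rt
Reagents that add atoms: none
Why: Chemoselective MnO2 oxidation of the secondary allylic alcohol gives the (E)-enone, the ring-saturated analogue of an ionone, and again leaves the C3 hydroxyl untouched.

Step 16
Reactants: 23 (E)-4-{(1R,4R,5S,6R)-5-[(tert-butyldimethylsilyl)oxy]-4-hydroxy-2,2,6-trimethylcyclohexyl}but-3-en-2-one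
Product: 24 (2E,4E)-5-{(1R,4R,5S,6R)-5-[(tert-butyldimethylsilyl)oxy]-4-hydroxy-2,2,6-trimethylcyclohexyl}-3-methylpenta-2,4-dienenitrile
Conditions: (EtO)2P(O)CH2CN, NaH, THF, 0 °C → rt; (2Z) isomer removed by chromatography
Reagents that add atoms: diethyl cyanomethylphosphonate CCOP(=O)(CC#N)OCC
Why: Horner–Wadsworth–Emmons olefination of an ionone-type methyl ketone with the pre-formed cyanomethylphosphonate anion is the standard C13-to-C15 extension of retinoid chemistry and should favour the (9E) trisubstituted alkene.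

Step 17
Reactants: 24 (2E,4E)-5-{(1R,4R,5S,6R)-5-[(tert-butyldimethylsilyl)oxy]-4-hydroxy-2,2,6-trimethylcyclohexyl}-3-methylpenta-2,4-dienenitrile
Product: 26 (2E,4E)-5-{(1R,4R,5S,6R)-5-[(tert-butyldimethylsilyl)oxy]-4-hydroxy-2,2,6-trimethylcyclohexyl}-3-methylpenta-2,4-dienal, via aldimine 25 (not isolated)
Conditions: i-Bu2AlH (2.5 equiv), CH2Cl2, −78 °C; aq. KNaC4H4O6
Reagents that add atoms: water O
Why: Partial reduction of a conjugated nitrile by i-Bu2AlH stops at the aluminated imine, whose hydrolysis on work-up gives the dienal with both alkene geometries retained.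

Step 18
Reactants: 26 (2E,4E)-5-{(1R,4R,5S,6R)-5-[(tert-butyldimethylsilyl)oxy]-4-hydroxy-2,2,6-trimethylcyclohexyl}-3-methylpenta-2,4-dienal; 27 triethyl 3-methyl-4-phosphonocrotonate
Product: 28 ethyl (2E,4E,6E,8E)-9-{(1R,4R,5S,6R)-5-[(tert-butyldimethylsilyl)oxy]-4-hydroxy-2,2,6-trimethylcyclohexyl}-3,7-dimethylnona-2,4,6,8-tetraenoate
Conditions: 27, n-BuLi, THF/DMPU, −78 °C; then 26, −78 → 0 °C
Reagents that add atoms: none
Why: Horner–Wadsworth–Emmons reaction of the lithiated C5 phosphonate with a dienal is the usual C15 + C5 route to retinoate esters and should form the new C11=C12 bond (E)-selectively.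

Step 19
Reactants: 28 ethyl (2E,4E,6E,8E)-9-{(1R,4R,5S,6R)-5-[(tert-butyldimethylsilyl)oxy]-4-hydroxy-2,2,6-trimethylcyclohexyl}-3,7-dimethylnona-2,4,6,8-tetraenoate
Product: 29 (2E,4E,6E,8E)-9-{(1R,4R,5S,6R)-5-[(tert-butyldimethylsilyl)oxy]-4-hydroxy-2,2,6-trimethylcyclohexyl}-3,7-dimethylnona-2,4,6,8-tetraen-1-ol
Conditions: i-Bu2AlH (3.5 equiv), CH2Cl2, −78 °C; aq. KNaC4H4O6
Reagents that add atoms: none
Why: i-Bu2AlH reduces the conjugated ethyl ester to the allylic alcohol by 1,2-hydride delivery without touching the tetraene.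

Step 20
Reactants: 29 (2E,4E,6E,8E)-9-{(1R,4R,5S,6R)-5-[(tert-butyldimethylsilyl)oxy]-4-hydroxy-2,2,6-trimethylcyclohexyl}-3,7-dimethylnona-2,4,6,8-tetraen-1-ol
Product: 30 (2E,4E,6E,8E)-9-{(1R,4R,5S,6R)-5-[(tert-butyldimethylsilyl)oxy]-4-hydroxy-2,2,6-trimethylcyclohexyl}-3,7-dimethylnona-2,4,6,8-tetraenal
Conditions: activated MnO2, CH2Cl2, rt, dark
Reagents that add atoms: none
Why: MnO2 oxidation of the polyenylic primary alcohol, the standard retinol-to-retinal conversion, leaves the saturated ring hydroxyl intact.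

Step 21
Reactants: 30 (2E,4E,6E,8E)-9-{(1R,4R,5S,6R)-5-[(tert-butyldimethylsilyl)oxy]-4-hydroxy-2,2,6-trimethylcyclohexyl}-3,7-dimethylnona-2,4,6,8-tetraenal (two molecules)
Product: 31 (3R,4S,5R,6R,3'R,4'S,5'R,6'R)-4,4'-bis[(tert-butyldimethylsilyl)oxy]-5,6,5',6'-tetrahydro-β,β-carotene-3,3'-diol
Conditions: TiCl3, LiAlH4, THF, reflux; then 30, rt → reflux, dark; brief warming in heptane to convert (15Z) into (15E)
Reagents that add atoms: none
Why: McMurry reductive coupling of two polyenals by low-valent titanium (pinacol coupling then deoxygenation), the known retinal-to-carotene dimerisation, forms the central C15=C15' bond, with the all-(E) isomer expected to dominate after thermal equilibration and the silyl ethers and isolated hydroxyls inert.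

Step 22
Reactants: 31 (3R,4S,5R,6R,3'R,4'S,5'R,6'R)-4,4'-bis[(tert-butyldimethylsilyl)oxy]-5,6,5',6'-tetrahydro-β,β-carotene-3,3'-diol
Product: 32 (3R,4S,5R,6R,3'R,4'S,5'R,6'R)-5,6,5',6'-tetrahydro-β,β-carotene-3,4,3',4'-tetrol
Conditions: Bu4NF, THF, rt, dark
Reagents that add atoms: none
Why: Fluoride-induced cleavage of the two equatorial silyl ethers proceeds under non-acidic conditions that the polyene tolerates.

Step 23
Reactants: 32 (3R,4S,5R,6R,3'R,4'S,5'R,6'R)-5,6,5',6'-tetrahydro-β,β-carotene-3,4,3',4'-tetrol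
Product: 34 (3R,4S,5R,6R,3'R,4'S,5'R,6'R)-5,6,5',6'-tetrahydro-β,β-carotene-3,4,3',4'-tetrol 4,4'-bis(hydrogen sulfate) (target), via bis(dibutylstannylene) acetal 33 (not isolated)
Conditions: Bu2SnO (2.2 equiv), MeOH, reflux, then evaporation; SO3·NMe3 (2.4 equiv), DMF, rt; sulfonic acid cation-exchange resin (H+ form), MeOH/H2O, 0 °C
Reagents that add atoms: sulfur trioxide–trimethylamine complex C[N+](C)(C)S(=O)(=O)[O-]
Why: Stannylene-acetal-directed sulfation of a cis-1,2-diol is known to activate the equatorial oxygen, so SO3·NMe3 should sulfate O4 while the axial O3, also shielded by the syn-axial C1 methyl, stays free, and the acidic resin then exchanges trimethylammonium for protons.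

Compound list
1 | (R)-solketal, (4R)-2,2-dimethyl-1,3-dioxolane-4-methanol | OC[C@@H]1COC(C)(C)O1 | starting material
2 | 2-methylprop-1-en-1-ylmagnesium bromide | CC(C)=C[Mg]Br | starting material
3 | (S)-glyceraldehyde acetonide, (4S)-2,2-dimethyl-1,3-dioxolane-4-carbaldehyde | O=C[C@@H]1COC(C)(C)O1 | intermediate
4 | 1-[(4S)-2,2-dimethyl-1,3-dioxolan-4-yl]-3-methylbut-2-en-1-ol (both carbinol epimers) | CC(C)=CC(O)[C@@H]1COC(C)(C)O1 | intermediate
5 | (4S)-4-{1-[(1-methoxyethenyl)oxy]-3-methylbut-2-en-1-yl}-2,2-dimethyl-1,3-dioxolane (mixed ketene acetal) | C=C(OC)OC(C=C(C)C)[C@@H]1COC(C)(C)O1 | intermediate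
6 | methyl (E)-5-[(4R)-2,2-dimethyl-1,3-dioxolan-4-yl]-3,3-dimethylpent-4-enoate | COC(=O)CC(C)(C)/C=C/[C@@H]1COC(C)(C)O1 | intermediate
7 | methyl (4E,6R)-6,7-dihydroxy-3,3-dimethylhept-4-enoate | COC(=O)CC(C)(C)/C=C/[C@@H](O)CO | intermediate
8 | methyl (E)-5-[(4R)-2,2-dibutyl-1,3,2-dioxastannolan-4-yl]-3,3-dimethylpent-4-enoate (stannylene acetal) | COC(=O)CC(C)(C)/C=C/[C@@H]1CO[Sn](CCCC)(CCCC)O1 | intermediate
9 | methyl (4E,6R)-6-hydroxy-7-[(4-methoxybenzyl)oxy]-3,3-dimethylhept-4-enoate | COC(=O)CC(C)(C)/C=C/[C@@H](O)COCc1ccc(OC)cc1 | intermediate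
10 | propanoyl chloride | CCC(=O)Cl | starting material
11 | methyl (4E,6R)-7-[(4-methoxybenzyl)oxy]-3,3-dimethyl-6-(propanoyloxy)hept-4-enoate | COC(=O)CC(C)(C)/C=C/[C@@H](OC(=O)CC)COCc1ccc(OC)cc1 | intermediate
12 | methyl (4E,6R)-7-[(4-methoxybenzyl)oxy]-3,3-dimethyl-6-{[(1E)-1-(trimethylsilyloxy)prop-1-en-1-yl]oxy}hept-4-enoate | C/C=C(/O[Si](C)(C)C)O[C@H](/C=C/C(C)(C)CC(=O)OC)COCc1ccc(OC)cc1 | intermediate
13 | trimethylsilyl (2R,3R)-6-methoxy-3-{(E)-3-[(4-methoxybenzyl)oxy]prop-1-en-1-yl}-2,4,4-trimethyl-6-oxohexanoate | COc1ccc(COC/C=C/[C@@H](C(C)(C)CC(=O)OC)[C@@H](C)C(=O)O[Si](C)(C)C)cc1 | intermediate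
14 | (2R,3R)-6-methoxy-3-{(E)-3-[(4-methoxybenzyl)oxy]prop-1-en-1-yl}-2,4,4-trimethyl-6-oxohexanoic acid | COc1ccc(COC/C=C/[C@@H](C(C)(C)CC(=O)OC)[C@@H](C)C(=O)O)cc1 | intermediate
15 | (2R,3R)-3-{(E)-3-[(4-methoxybenzyl)oxy]prop-1-en-1-yl}-2,4,4-trimethylhexane-1,6-diol | COc1ccc(COC/C=C/[C@@H](C(C)(C)CCO)[C@@H](C)CO)cc1 | intermediate
16 | (2R,3R)-3-{(E)-3-[(4-methoxybenzyl)oxy]prop-1-en-1-yl}-2,4,4-trimethylhexanedial | COc1ccc(COC/C=C/[C@@H](C(C)(C)CC=O)[C@@H](C)C=O)cc1 | intermediate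
17 | (2S,3R,4R)-2-hydroxy-4-{(E)-3-[(4-methoxybenzyl)oxy]prop-1-en-1-yl}-3,5,5-trimethylcyclohexan-1-one | COc1ccc(COC/C=C/[C@@H]2[C@@H](C)[C@H](O)C(=O)CC2(C)C)cc1 | intermediate
18 | (2S,3R,4R)-2-[(tert-butyldimethylsilyl)oxy]-4-{(E)-3-[(4-methoxybenzyl)oxy]prop-1-en-1-yl}-3,5,5-trimethylcyclohexan-1-one | COc1ccc(COC/C=C/[C@@H]2[C@@H](C)[C@H](O[Si](C)(C)C(C)(C)C)C(=O)CC2(C)C)cc1 | intermediate
19 | (1R,2S,3R,4R)-2-[(tert-butyldimethylsilyl)oxy]-4-{(E)-3-[(4-methoxybenzyl)oxy]prop-1-en-1-yl}-3,5,5-trimethylcyclohexan-1-ol | COc1ccc(COC/C=C/[C@@H]2[C@@H](C)[C@H](O[Si](C)(C)C(C)(C)C)[C@H](O)CC2(C)C)cc1 | intermediate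
20 | (1R,2S,3R,4R)-2-[(tert-butyldimethylsilyl)oxy]-4-[(E)-3-hydroxyprop-1-en-1-yl]-3,5,5-trimethylcyclohexan-1-ol | OC/C=C/[C@@H]1[C@@H](C)[C@H](O[Si](C)(C)C(C)(C)C)[C@H](O)CC1(C)C | intermediate
21 | (E)-3-{(1R,4R,5S,6R)-5-[(tert-butyldimethylsilyl)oxy]-4-hydroxy-2,2,6-trimethylcyclohexyl}prop-2-enal | O=C/C=C/[C@@H]1[C@@H](C)[C@H](O[Si](C)(C)C(C)(C)C)[C@H](O)CC1(C)C | intermediate
22 | (E)-4-{(1R,4R,5S,6R)-5-[(tert-butyldimethylsilyl)oxy]-4-hydroxy-2,2,6-trimethylcyclohexyl}but-3-en-2-ol (both carbinol epimers) | CC(O)/C=C/[C@@H]1[C@@H](C)[C@H](O[Si](C)(C)C(C)(C)C)[C@H](O)CC1(C)C | intermediate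
23 | (E)-4-{(1R,4R,5S,6R)-5-[(tert-butyldimethylsilyl)oxy]-4-hydroxy-2,2,6-trimethylcyclohexyl}but-3-en-2-one | CC(=O)/C=C/[C@@H]1[C@@H](C)[C@H](O[Si](C)(C)C(C)(C)C)[C@H](O)CC1(C)C | intermediate
24 | (2E,4E)-5-{(1R,4R,5S,6R)-5-[(tert-butyldimethylsilyl)oxy]-4-hydroxy-2,2,6-trimethylcyclohexyl}-3-methylpenta-2,4-dienenitrile | N#C/C=C(C)/C=C/[C@@H]1[C@@H](C)[C@H](O[Si](C)(C)C(C)(C)C)[C@H](O)CC1(C)C | intermediate
25 | (2E,4E)-5-{(1R,4R,5S,6R)-5-[(tert-butyldimethylsilyl)oxy]-4-hydroxy-2,2,6-trimethylcyclohexyl}-3-methylpenta-2,4-dien-1-imine (formed as its N-aluminium derivative) | N=C/C=C(C)/C=C/[C@@H]1[C@@H](C)[C@H](O[Si](C)(C)C(C)(C)C)[C@H](O)CC1(C)C | intermediate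
26 | (2E,4E)-5-{(1R,4R,5S,6R)-5-[(tert-butyldimethylsilyl)oxy]-4-hydroxy-2,2,6-trimethylcyclohexyl}-3-methylpenta-2,4-dienal | O=C/C=C(C)/C=C/[C@@H]1[C@@H](C)[C@H](O[Si](C)(C)C(C)(C)C)[C@H](O)CC1(C)C | intermediate
27 | triethyl 3-methyl-4-phosphonocrotonate, ethyl (E)-4-(diethoxyphosphoryl)-3-methylbut-2-enoate | CCOC(=O)/C=C(\C)CP(=O)(OCC)OCC | starting material
28 | ethyl (2E,4E,6E,8E)-9-{(1R,4R,5S,6R)-5-[(tert-butyldimethylsilyl)oxy]-4-hydroxy-2,2,6-trimethylcyclohexyl}-3,7-dimethylnona-2,4,6,8-tetraenoate | CCOC(=O)/C=C(C)/C=C/C=C(C)/C=C/[C@@H]1[C@@H](C)[C@H](O[Si](C)(C)C(C)(C)C)[C@H](O)CC1(C)C | intermediate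
29 | (2E,4E,6E,8E)-9-{(1R,4R,5S,6R)-5-[(tert-butyldimethylsilyl)oxy]-4-hydroxy-2,2,6-trimethylcyclohexyl}-3,7-dimethylnona-2,4,6,8-tetraen-1-ol | OC/C=C(C)/C=C/C=C(C)/C=C/[C@@H]1[C@@H](C)[C@H](O[Si](C)(C)C(C)(C)C)[C@H](O)CC1(C)C | intermediate
30 | (2E,4E,6E,8E)-9-{(1R,4R,5S,6R)-5-[(tert-butyldimethylsilyl)oxy]-4-hydroxy-2,2,6-trimethylcyclohexyl}-3,7-dimethylnona-2,4,6,8-tetraenal | O=C/C=C(C)/C=C/C=C(C)/C=C/[C@@H]1[C@@H](C)[C@H](O[Si](C)(C)C(C)(C)C)[C@H](O)CC1(C)C | intermediate
31 | (3R,4S,5R,6R,3'R,4'S,5'R,6'R)-4,4'-bis[(tert-butyldimethylsilyl)oxy]-5,6,5',6'-tetrahydro-β,β-carotene-3,3'-diol | CC(/C=C/C=C(C)/C=C/[C@@H]1[C@@H](C)[C@H](O[Si](C)(C)C(C)(C)C)[C@H](O)CC1(C)C)=C\C=C\C=C(C)\C=C\C=C(C)\C=C\[C@@H]1[C@@H](C)[C@H](O[Si](C)(C)C(C)(C)C)[C@H](O)CC1(C)C | intermediate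
32 | (3R,4S,5R,6R,3'R,4'S,5'R,6'R)-5,6,5',6'-tetrahydro-β,β-carotene-3,4,3',4'-tetrol | CC(/C=C/C=C(C)/C=C/[C@@H]1[C@@H](C)[C@H](O)[C@H](O)CC1(C)C)=C\C=C\C=C(C)\C=C\C=C(C)\C=C\[C@@H]1[C@@H](C)[C@H](O)[C@H](O)CC1(C)C | intermediate
33 | 3,4:3',4'-bis-O-(dibutylstannylene) derivative of 32 | CC(/C=C/C=C(C)/C=C/[C@@H]1[C@@H](C)[C@@H]2O[Sn](CCCC)(CCCC)O[C@@H]2CC1(C)C)=C\C=C\C=C(C)\C=C\C=C(C)\C=C\[C@@H]1[C@@H](C)[C@@H]2O[Sn](CCCC)(CCCC)O[C@@H]2CC1(C)C | intermediate
34 | (3R,4S,5R,6R,3'R,4'S,5'R,6'R)-5,6,5',6'-tetrahydro-β,β-carotene-3,4,3',4'-tetrol 4,4'-bis(hydrogen sulfate) | CC(/C=C/C=C(C)/C=C/[C@@H]1[C@@H](C)[C@H](OS(=O)(=O)O)[C@H](O)CC1(C)C)=C\C=C\C=C(C)\C=C\C=C(C)\C=C\[C@@H]1[C@@H](C)[C@H](OS(=O)(=O)O)[C@H](O)CC1(C)C | target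

Total step count: 23. Longest linear sequence: 23 steps (steps 1–23 from (R)-solketal; the route is linear, the two halves being joined in step 21).

Steps most likely to fail

Step 9. The carbene may engage the C4 aldehyde first and give the transposed ketol, the amine base may trigger aldol closure to five-membered rings or epimerise C5 before the ring forms, and the C4 hydroxyl may form partly axial. The fallback closes the same C3–C4 bond reductively. Dialdehyde 16 would be treated with SmI2 (THF, t-BuOH, −78 °C), the ketyl pinacol cyclisation known to turn 1,6-dialdehydes into cis-cyclohexane-1,2-diols with the oxygen next to a branched carbon anti to that branch. This should give (1R,2S,3R,4R)-4-{(E)-3-[(4-methoxybenzyl)oxy]prop-1-en-1-yl}-3,5,5-trimethylcyclohexane-1,2-diol F1. Silylation of its less hindered equatorial C4 hydroxyl (t-BuMe2SiCl, imidazole, DMF) rejoins the route at 19.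

Step 6. Incomplete control of enolate geometry, leakage through a boat transition state at the congested tert-alkyl terminus, or competing enolisation of the second ester would erode the C5/C6 relationship. The fallback sets out from allylic alcohol 9 and uses a thermal, base-free rearrangement. Heating 9 with 1,1-dimethoxy-N,N-dimethylpropan-1-amine F2 (made from N,N-dimethylpropanamide with dimethyl sulfate, then NaOMe) in xylene at 140 °C is an Eschenmoser–Claisen rearrangement. Through the ketene N,O-acetal with methyl cis to oxygen and the same chair it should give the anti amide methyl (4R,5R)-6-(dimethylamino)-4-{(E)-3-[(4-methoxybenzyl)oxy]prop-1-en-1-yl}-3,3,5-trimethyl-6-oxohexanoate F3. LiH2NBH3 in THF then reduces both the tertiary amide and the ester, rejoining the route at diol 15.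

Step 23. Sulfation may stray to the axial O3 or go twice on one ring, and heating with the tin oxide or contact with the acidic resin may isomerise or degrade the polyene. The fallback replaces regiocontrol by protecting-group differentiation and sets out from 31, whose C3 hydroxyls are free and whose C4 oxygens are silylated. Acetylation (Ac2O, DMAP, pyridine) gives (3R,4S,5R,6R,3'R,4'S,5'R,6'R)-4,4'-bis[(tert-butyldimethylsilyl)oxy]-5,6,5',6'-tetrahydro-β,β-carotene-3,3'-diyl diacetate F4. HF·pyridine in THF/pyridine, chosen over basic fluoride to suppress acetyl migration, gives (3R,4S,5R,6R,3'R,4'S,5'R,6'R)-4,4'-dihydroxy-5,6,5',6'-tetrahydro-β,β-carotene-3,3'-diyl diacetate F5. SO3·pyridine in DMF sulfates the only free hydroxyls to give (3R,4S,5R,6R,3'R,4'S,5'R,6'R)-3,3'-diacetoxy-5,6,5',6'-tetrahydro-β,β-carotene-4,4'-diyl bis(hydrogen sulfate) F6. K2CO3 in MeOH followed by the acidic resin then returns to the route at 34.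

Further compounds
F1 | step 9 | (1R,2S,3R,4R)-4-{(E)-3-[(4-methoxybenzyl)oxy]prop-1-en-1-yl}-3,5,5-trimethylcyclohexane-1,2-diol | COc1ccc(COC/C=C/[C@@H]2[C@@H](C)[C@H](O)[C@H](O)CC2(C)C)cc1
F2 | step 6 | 1,1-dimethoxy-N,N-dimethylpropan-1-amine | CCC(OC)(OC)N(C)C
F3 | step 6 | methyl (4R,5R)-6-(dimethylamino)-4-{(E)-3-[(4-methoxybenzyl)oxy]prop-1-en-1-yl}-3,3,5-trimethyl-6-oxohexanoate | COc1ccc(COC/C=C/[C@@H](C(C)(C)CC(=O)OC)[C@@H](C)C(=O)N(C)C)cc1
F4 | step 23 | (3R,4S,5R,6R,3'R,4'S,5'R,6'R)-4,4'-bis[(tert-butyldimethylsilyl)oxy]-5,6,5',6'-tetrahydro-β,β-carotene-3,3'-diyl diacetate | CC(/C=C/C=C(C)/C=C/[C@@H]1[C@@H](C)[C@H](O[Si](C)(C)C(C)(C)C)[C@H](OC(C)=O)CC1(C)C)=C\C=C\C=C(C)\C=C\C=C(C)\C=C\[C@@H]1[C@@H](C)[C@H](O[Si](C)(C)C(C)(C)C)[C@H](OC(C)=O)CC1(C)C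
F5 | step 23 | (3R,4S,5R,6R,3'R,4'S,5'R,6'R)-4,4'-dihydroxy-5,6,5',6'-tetrahydro-β,β-carotene-3,3'-diyl diacetate | CC(/C=C/C=C(C)/C=C/[C@@H]1[C@@H](C)[C@H](O)[C@H](OC(C)=O)CC1(C)C)=C\C=C\C=C(C)\C=C\C=C(C)\C=C\[C@@H]1[C@@H](C)[C@H](O)[C@H](OC(C)=O)CC1(C)C
F6 | step 23 | (3R,4S,5R,6R,3'R,4'S,5'R,6'R)-3,3'-diacetoxy-5,6,5',6'-tetrahydro-β,β-carotene-4,4'-diyl bis(hydrogen sulfate) | CC(/C=C/C=C(C)/C=C/[C@@H]1[C@@H](C)[C@H](OS(=O)(=O)O)[C@H](OC(C)=O)CC1(C)C)=C\C=C\C=C(C)\C=C\C=C(C)\C=C\[C@@H]1[C@@H](C)[C@H](OS(=O)(=O)O)[C@H](OC(C)=O)CC1(C)C
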